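What I watched first in alder was the leftover: each complex can take 3 incoming ligands, so whatever is charged beyond that stays free once the exchanges are nearly finished. I called this the surplus, the equivalents charged minus 3, and froze the free ligand at that value for the late part of a run.

| setting | dusk | midnight | ash | elm | alder |
|---|---|---|---|---|---|
| starting complex | 0.10 M | 0.10 M | 0.10 M | 0.10 M | 0.10 M |
| incoming ligand | 1.3 equiv | 5 equiv | 1.00 equiv | 1.20 equiv | 4.00 equiv |
| remark | run made earlier | run made earlier |  |  |  |
| time |  |  | 10 h | 10 h | 10 h |

| run | time / h | complex with two exchanged / % | complex with three exchanged / % |
|---|---|---|---|
| dusk | 0.333 | 3 | 0 |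
| dusk | 1.00 | 6 | 3 |
| dusk | 2.00 | 8 | 7 |
| dusk | 2.50 | 9 | 8 |
| dusk | 4.00 | 12 | 12 |
| dusk | 5.00 | 12 | 13 |
| midnight | 0.417 | 12 | 15 |
| midnight | 0.667 | 13 | 22 |
| midnight | 1.00 | 16 | 36 |
| midnight | 2.00 | 13 | 55 |
| midnight | 3.00 | 11 | 70 |
| midnight | 5.00 | 5 | 88 |

(each reading ± 1.5 percentage points)

- which of these holds the largest part of the starting complex at the end of ash (complex with one exchanged / complex with two exchanged / complex with three exchanged / starting complex)
- which of these holds the largest part of the starting complex at the end of elm (complex with one exchanged / complex with two exchanged / complex with three exchanged / starting complex)
- which of these holds the largest part of the starting complex at the end of alder (complex with one exchanged / complex with two exchanged / complex with three exchanged / starting complex)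
- complex with two exchanged at the end of alder, in percent of the starting complex charged

My bench rule was that, with free ligand frozen and the starting complex charged alike, the tail of a run depends on surplus times time, which I called the dose, counted in hours at one equivalent of surplus:

surplus: alder 1.00 equiv, midnight 2.00 equiv

dose: alder at the asked time, 10.0 h; midnight at its last reading, 10.0 h

So I read alder's end off midnight's last readings, 5 % of the complex with two exchanged and 88 % of the complex with three exchanged. I expected alder to end somewhat below the first of these and above the second, since alder's charge stands closer to midnight's than its surplus does, which I reckoned would put it somewhat ahead early on.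

The rule stops where charged over needed falls below one. That ratio is 1.33 for alder but 0.333 for ash and 0.400 for elm, where the incoming ligand is the limiting reagent and the surplus is negative. Dusk, with more ligand than either, read 25.0 % in the complexes with two and three exchanged together at 5.00 h, so for ash and elm I expected the complex with one exchanged to lead.

The forecast gave complex with one exchanged for ash, complex with one exchanged for elm, complex with three exchanged for alder and 2 % of the complex with two exchanged, lower than my mark, holding that “Free ligand is then what matters”.

Alder gave 3.63 % of the complex with two exchanged at 10.0 h, under my mark, with 94.2 % in the complex with three exchanged, while ash and elm ended with 56.9 % and 56.8 % in the complex with one exchanged. The leaving ligand stood at 1.29 % of the charge in alder at that time. Against the surplus of 1.00 equiv, alder still held 1.08 equiv of incoming ligand.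

    starting complex + incoming ligand ⇌ leaving ligand + complex with one exchanged (K = 0.920, k = 0.00370 L mol⁻¹ s⁻¹)
    complex with one exchanged + incoming ligand ⇌ leaving ligand + complex with two exchanged (K = 0.0610, k = 0.00160 L mol⁻¹ s⁻¹)
    complex with two exchanged + incoming ligand ⇌ leaving ligand + complex with three exchanged (K = 0.430, k = 0.00450 L mol⁻¹ s⁻¹)
    leaving ligand → by-product carried off (k = 6.70 × 10⁻⁴ s⁻¹)

For the neighbour of alder charged with 2.40 equiv, the surplus is negative, −0.600 equiv, so at least 0.600 exchanges per complex stay undone. It ended with 0.800 undone per complex, 54.6 % of the complex with three exchanged and 13.9 % of the complex with two exchanged.

The runs come from a simulation with made-up constants, noise included.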